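**Retrosynthetic overview**
1. Locants follow the cyclodeca[b]furan skeleton of the target (O1, C2=O, C3=CH2, C3a, C4 to C11, C11a). The last operations are desilylation and, before it, installation of the C4 ester by Mitsunobu inversion of a 4-epi alcohol.
2. Key step: the ten-membered carbocycle and the C3a and C4 stereocentres are made together by an intramolecular CrCl2-mediated allylation (C3a–C4 bond) of a tethered aldehyde by a 3-(bromomethyl)butenolide; the carbocycle is not closed by olefin metathesis or by a vinyl–aldehyde coupling.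
3. The butenolide comes from ring-closing metathesis of a 2-(bromomethyl)acrylate; C8–C9 comes from a B-alkyl Suzuki coupling of a (Z)-vinyl iodide whose geometry is fixed by alkyne carbomagnesiation.
4. The C11/C11a syn-diol comes from a Brown γ-alkoxyallylboration; C6 comes from an Evans alkylation.
5. Ring order: butenolide first (step 13), then the cyclodecene (step 14).

Assumption: the acyl group is (2R)-2-methylbutanoyl exactly as the SMILES encodes it, and 5, 11, 14, 23, 28 and (−)-Ipc2BOMe are taken as purchasable; TBS = tert-butyldimethylsilyl.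

**Route**

Step 1
Reactants: 1 prop-2-yn-1-ol
Product: 3 (2Z)-3-iodo-2-methylprop-2-en-1-ol, via vinylmagnesium alkoxide 2 (not isolated)
Conditions: MeMgBr (2.5 equiv), CuI (10 mol %), THF, −10 to 20 °C; then I2, −20 °C; aq NH4Cl
Reagents that add atoms: methylmagnesium bromide C[Mg]Br; iodine [I][I]
Why: Copper-catalysed anti-carbomagnesiation of the propargylic alkoxide places the new C–Mg bond cis to CH2O through the magnesium chelate, and iodinolysis with retention fixes the Z trisubstituted olefin that becomes C9=C10.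

Step 2
Reactants: 3 (2Z)-3-iodo-2-methylprop-2-en-1-ol
Product: 4 (2Z)-3-iodo-2-methylprop-2-enal
Conditions: MnO2 (15 equiv), CH2Cl2, 20 °C, dark; filtered and used as a solution
Reagents that add atoms: none
Why: Heterogeneous MnO2 oxidation of the allylic alcohol is neutral and does not isomerise the Z iodoenal.

Step 3
Reactants: 4 (2Z)-3-iodo-2-methylprop-2-enal; 5 1-methoxy-4-(prop-2-en-1-yloxy)benzene
Product: 8 (3R,4R,5Z)-6-iodo-3-(4-methoxyphenoxy)-5-methylhexa-1,5-dien-4-ol, via allylborane 6 (not isolated), via borinate ester 7 (not isolated)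
Conditions: 5, sec-BuLi, THF, −78 °C; (−)-Ipc2BOMe; BF3·OEt2; then 4, −78 °C; NaOH, H2O2, 0 °C
Reagents that add atoms: none
Why: Brown γ-alkoxyallylboration, in which the Z aryloxyallylborane adds through a chair transition state so that its Z geometry gives the syn diol monoether and the isopinocampheyl groups derived from (+)-α-pinene select the aldehyde face that gives 3R,4R (the future C11a and C11).

Step 4
Reactants: 8 (3R,4R,5Z)-6-iodo-3-(4-methoxyphenoxy)-5-methylhexa-1,5-dien-4-ol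
Product: 9 tert-butyl{[(3R,4R,5Z)-6-iodo-3-(4-methoxyphenoxy)-5-methylhexa-1,5-dien-4-yl]oxy}dimethylsilane
Conditions: TBSOTf, 2,6-lutidine, CH2Cl2, −78 to 0 °C
Reagents that add atoms: tert-butyldimethylsilyl trifluoromethanesulfonate CC(C)(C)[Si](C)(C)OS(=O)(=O)C(F)(F)F
Why: Silyl triflate silylation protects the hindered secondary allylic alcohol without touching a stereocentre.

Step 5
Reactants: 10 but-3-enoic acid; 11 (4R)-4-benzyl-1,3-oxazolidin-2-one
Product: 13 (4R)-4-benzyl-3-(but-3-enoyl)-1,3-oxazolidin-2-one, via mixed pivalic anhydride 12 (not isolated)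
Conditions: t-BuCOCl, Et3N, THF, −20 °C; then 11, LiCl, −20 to 20 °C
Reagents that add atoms: none
Why: N-Acylation of the Evans auxiliary through the mixed anhydride with LiCl activation is mild enough to keep the double bond out of conjugation.

Step 6
Reactants: 13 (4R)-4-benzyl-3-(but-3-enoyl)-1,3-oxazolidin-2-one; 14 2-bromo-N-methoxy-N-methylacetamide
Product: 16 (3R)-3-{[(4R)-4-benzyl-2-oxo-1,3-oxazolidin-3-yl]carbonyl}-N-methoxy-N-methylpent-4-enamide, via sodium enolate 15 (not isolated)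
Conditions: NaN(SiMe3)2, THF, −78 °C; then 14, −78 to −40 °C
Reagents that add atoms: none
Why: Evans asymmetric alkylation, in which the chelated Z enolate is alkylated at its α-carbon on the face opposite the benzyl group and so sets the future C6 stereocentre.

Step 7
Reactants: 16 (3R)-3-{[(4R)-4-benzyl-2-oxo-1,3-oxazolidin-3-yl]carbonyl}-N-methoxy-N-methylpent-4-enamide
Product: 17 (3R)-3-(hydroxymethyl)-N-methoxy-N-methylpent-4-enamide
Conditions: LiBH4, Et2O/THF, 0 °C
Reagents that add atoms: none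
Why: Reductive cleavage of the imide by LiBH4 gives the primary alcohol and returns the auxiliary, while the less electrophilic Weinreb amide is left intact.

Step 8
Reactants: 17 (3R)-3-(hydroxymethyl)-N-methoxy-N-methylpent-4-enamide
Product: 18 (3R)-3-{[(tert-butyldimethylsilyl)oxy]methyl}-N-methoxy-N-methylpent-4-enamide
Conditions: TBSCl, imidazole, DMF, 20 °C
Reagents that add atoms: tert-butyldimethylsilyl chloride CC(C)(C)[Si](C)(C)Cl
Why: Imidazole-promoted silylation caps the primary alcohol at once, before it can lactonise onto the amide.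

Step 9
Reactants: 18 (3R)-3-{[(tert-butyldimethylsilyl)oxy]methyl}-N-methoxy-N-methylpent-4-enamide; 9 tert-butyl{[(3R,4R,5Z)-6-iodo-3-(4-methoxyphenoxy)-5-methylhexa-1,5-dien-4-yl]oxy}dimethylsilane
Product: 20 (3S,6Z,8R,9R)-8-[(tert-butyldimethylsilyl)oxy]-3-{[(tert-butyldimethylsilyl)oxy]methyl}-N-methoxy-9-(4-methoxyphenoxy)-N,7-dimethylundeca-6,10-dienamide, via alkylborane 19 (not isolated)
Conditions: 18, 9-BBN-H, THF, 20 °C; then aq Cs2CO3, 9, Pd(dppf)Cl2·CH2Cl2 (5 mol %), AsPh3, DMF, 20 °C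
Reagents that add atoms: none
Why: B-alkyl Suzuki–Miyaura coupling, in which anti-Markovnikov hydroboration of the vinyl group and cross-coupling under zerovalent palladium catalysis form C8–C9 with retention of the Z geometry.

Step 10
Reactants: 20 (3S,6Z,8R,9R)-8-[(tert-butyldimethylsilyl)oxy]-3-{[(tert-butyldimethylsilyl)oxy]methyl}-N-methoxy-9-(4-methoxyphenoxy)-N,7-dimethylundeca-6,10-dienamide
Product: 21 (3S,6Z,8R,9R)-8-[(tert-butyldimethylsilyl)oxy]-3-{[(tert-butyldimethylsilyl)oxy]methyl}-9-hydroxy-N-methoxy-N,7-dimethylundeca-6,10-dienamide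
Conditions: (NH4)2Ce(NO3)6 (2.5 equiv), pyridine, MeCN/H2O 4:1, 0 °C
Reagents that add atoms: none
Why: Oxidative dearylation of the 4-methoxyphenyl ether (single-electron oxidation of the electron-rich arene, lost as benzoquinone) frees the C11a hydroxyl after the basic coupling, so no silyl migration can occur.

Step 11
Reactants: 21 (3S,6Z,8R,9R)-8-[(tert-butyldimethylsilyl)oxy]-3-{[(tert-butyldimethylsilyl)oxy]methyl}-9-hydroxy-N-methoxy-N,7-dimethylundeca-6,10-dienamide
Product: 22 (3S,6Z,8R,9R)-8-[(tert-butyldimethylsilyl)oxy]-3-{[(tert-butyldimethylsilyl)oxy]methyl}-9-hydroxy-7-methylundeca-6,10-dienal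
Conditions: i-Bu2AlH (2.5 equiv), THF, −78 °C; aq KNaC4H4O6
Reagents that add atoms: none
Why: Weinreb amide reduction stops at the chelated tetrahedral aluminium intermediate, which releases the aldehyde only on work-up.

Step 12
Reactants: 22 (3S,6Z,8R,9R)-8-[(tert-butyldimethylsilyl)oxy]-3-{[(tert-butyldimethylsilyl)oxy]methyl}-9-hydroxy-7-methylundeca-6,10-dienal; 23 2-(bromomethyl)prop-2-enoic acid
Product: 24 (3R,4R,5Z,9S)-4-[(tert-butyldimethylsilyl)oxy]-9-{[(tert-butyldimethylsilyl)oxy]methyl}-5-methyl-11-oxoundeca-1,5-dien-3-yl 2-(bromomethyl)prop-2-enoate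
Conditions: N,N'-diisopropylcarbodiimide, DMAP (5 mol %), CH2Cl2, 0 °C
Reagents that add atoms: none
Why: Steglich esterification acylates the only free hydroxyl with retention at the future C11a.

Step 13
Reactants: 24 (3R,4R,5Z,9S)-4-[(tert-butyldimethylsilyl)oxy]-9-{[(tert-butyldimethylsilyl)oxy]methyl}-5-methyl-11-oxoundeca-1,5-dien-3-yl 2-(bromomethyl)prop-2-enoate
Product: 25 (3S,6Z,8R)-8-[(2R)-4-(bromomethyl)-5-oxo-2,5-dihydrofuran-2-yl]-8-[(tert-butyldimethylsilyl)oxy]-3-{[(tert-butyldimethylsilyl)oxy]methyl}-7-methyloct-6-enal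
Conditions: second-generation Grubbs catalyst (H2IMes)(PCy3)Cl2Ru=CHPh (10 mol %), toluene, 0.005 mol/L, 80 °C
Reagents that add atoms: none
Why: Ring-closing metathesis between the vinyl group and the acrylate olefin closes the butenolide with loss of ethene, while the trisubstituted Z olefin and the aldehyde do not react.

Step 14
Reactants: 25 (3S,6Z,8R)-8-[(2R)-4-(bromomethyl)-5-oxo-2,5-dihydrofuran-2-yl]-8-[(tert-butyldimethylsilyl)oxy]-3-{[(tert-butyldimethylsilyl)oxy]methyl}-7-methyloct-6-enal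
Product: 27 (3aS,4R,6S,9Z,11R,11aR)-11-[(tert-butyldimethylsilyl)oxy]-6-{[(tert-butyldimethylsilyl)oxy]methyl}-4-hydroxy-10-methyl-3-methylidene-3a,4,5,6,7,8,11,11a-octahydrocyclodeca[b]furan-2(3H)-one, via allylchromium species 26 (not isolated)
Conditions: CrCl2 (10 equiv), THF/DMF 4:1, 25 °C, slow addition of 25 to a final 0.002 mol/L; aq NH4Cl
Reagents that add atoms: none
Why: Proposed new method: intramolecular Nozaki–Hiyama–Kishi-type allylation in which divalent chromium inserts into the C–Br bond and the resulting allylchromium adds through its ring γ-carbon (future C3a) to the tethered aldehyde in a chair Zimmerman–Traxler transition state, bonding on the butenolide face opposite the C11a side chain (trans-fused lactone, 3aS) and, because the allyl unit is ring-locked as an E-type reagent with the aldehyde chain equatorial, giving the anti adduct (4R, the C4 epimer that step 15 inverts); the closest known reactions are the intermolecular chromium-mediated allylation of aldehydes with 3-(bromomethyl)furan-2(5H)-one and the intramolecular chromium allylation of 2-(bromomethyl)acrylates that closes ten-membered germacranolide rings.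

Step 15
Reactants: 27 (3aS,4R,6S,9Z,11R,11aR)-11-[(tert-butyldimethylsilyl)oxy]-6-{[(tert-butyldimethylsilyl)oxy]methyl}-4-hydroxy-10-methyl-3-methylidene-3a,4,5,6,7,8,11,11a-octahydrocyclodeca[b]furan-2(3H)-one; 28 (2R)-2-methylbutanoic acid
Product: 29 (3aS,4S,6S,9Z,11R,11aR)-11-[(tert-butyldimethylsilyl)oxy]-6-{[(tert-butyldimethylsilyl)oxy]methyl}-10-methyl-3-methylidene-2-oxo-2,3,3a,4,5,6,7,8,11,11a-decahydrocyclodeca[b]furan-4-yl (2R)-2-methylbutanoate
Conditions: PPh3, diisopropyl azodicarboxylate, toluene, 0 to 20 °C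
Reagents that add atoms: none
Why: Mitsunobu esterification, in which the carboxylate displaces the alkoxyphosphonium ion of the C4 alcohol with inversion (4R to 4S), installs the ester and the last ring stereocentre in one operation and leaves the α-stereocentre of the acid untouched.

Step 16
Reactants: 29 (3aS,4S,6S,9Z,11R,11aR)-11-[(tert-butyldimethylsilyl)oxy]-6-{[(tert-butyldimethylsilyl)oxy]methyl}-10-methyl-3-methylidene-2-oxo-2,3,3a,4,5,6,7,8,11,11a-decahydrocyclodeca[b]furan-4-yl (2R)-2-methylbutanoate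
Product: 30 (3aS,4S,6S,9Z,11R,11aR)-11-hydroxy-6-(hydroxymethyl)-10-methyl-3-methylidene-2-oxo-2,3,3a,4,5,6,7,8,11,11a-decahydrocyclodeca[b]furan-4-yl (2R)-2-methylbutanoate
Conditions: HF·pyridine, pyridine, THF, 0 to 20 °C
Reagents that add atoms: none
Why: Fluoride-mediated desilylation under buffered, weakly acidic conditions removes both silyl ethers while the α-methylene lactone and the ester survive.

**Compound list**

1 | prop-2-yn-1-ol | C#CCO | starting material
2 | bromomagnesium (2Z)-3-(bromomagnesio)-2-methylprop-2-en-1-olate | Br[Mg]/C=C(/C)CO[Mg]Br | intermediate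
3 | (2Z)-3-iodo-2-methylprop-2-en-1-ol | OC/C(C)=C\I | intermediate
4 | (2Z)-3-iodo-2-methylprop-2-enal | O=C/C(C)=C\I | intermediate
5 | 1-methoxy-4-(prop-2-en-1-yloxy)benzene | C=CCOc1ccc(OC)cc1 | starting material
6 | [(2Z)-3-(4-methoxyphenoxy)prop-2-en-1-yl]bis[(1R,2S,3R,5R)-2,6,6-trimethylbicyclo[3.1.1]heptan-3-yl]borane | COc1ccc(O/C=C\CB([C@@H]2C[C@@H]3C[C@H]([C@H]2C)C3(C)C)[C@@H]2C[C@@H]3C[C@H]([C@H]2C)C3(C)C)cc1 | intermediate
7 | (3R,4R,5Z)-6-iodo-3-(4-methoxyphenoxy)-5-methylhexa-1,5-dien-4-yl bis[(1R,2S,3R,5R)-2,6,6-trimethylbicyclo[3.1.1]heptan-3-yl]borinate | C=C[C@@H](Oc1ccc(OC)cc1)[C@H](OB([C@@H]1C[C@@H]2C[C@H]([C@H]1C)C2(C)C)[C@@H]1C[C@@H]2C[C@H]([C@H]1C)C2(C)C)/C(C)=C\I | intermediate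
8 | (3R,4R,5Z)-6-iodo-3-(4-methoxyphenoxy)-5-methylhexa-1,5-dien-4-ol | C=C[C@@H](Oc1ccc(OC)cc1)[C@H](O)/C(C)=C\I | intermediate
9 | tert-butyl{[(3R,4R,5Z)-6-iodo-3-(4-methoxyphenoxy)-5-methylhexa-1,5-dien-4-yl]oxy}dimethylsilane | C=C[C@@H](Oc1ccc(OC)cc1)[C@H](O[Si](C)(C)C(C)(C)C)/C(C)=C\I | intermediate
10 | but-3-enoic acid | C=CCC(=O)O | starting material
11 | (4R)-4-benzyl-1,3-oxazolidin-2-one | O=C1N[C@H](Cc2ccccc2)CO1 | starting material
12 | but-3-enoic 2,2-dimethylpropanoic anhydride | C=CCC(=O)OC(=O)C(C)(C)C | intermediate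
13 | (4R)-4-benzyl-3-(but-3-enoyl)-1,3-oxazolidin-2-one | C=CCC(=O)N1[C@H](Cc2ccccc2)COC1=O | intermediate
14 | 2-bromo-N-methoxy-N-methylacetamide | BrCC(=O)N(C)OC | starting material
15 | sodium (1Z)-1-[(4R)-4-benzyl-2-oxo-1,3-oxazolidin-3-yl]buta-1,3-dien-1-olate | [Na+].C=C/C=C(\[O-])N1[C@H](Cc2ccccc2)COC1=O | intermediate
16 | (3R)-3-{[(4R)-4-benzyl-2-oxo-1,3-oxazolidin-3-yl]carbonyl}-N-methoxy-N-methylpent-4-enamide | C=C[C@@H](CC(=O)N(C)OC)C(=O)N1[C@H](Cc2ccccc2)COC1=O | intermediate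
17 | (3R)-3-(hydroxymethyl)-N-methoxy-N-methylpent-4-enamide | C=C[C@H](CO)CC(=O)N(C)OC | intermediate
18 | (3R)-3-{[(tert-butyldimethylsilyl)oxy]methyl}-N-methoxy-N-methylpent-4-enamide | C=C[C@H](CO[Si](C)(C)C(C)(C)C)CC(=O)N(C)OC | intermediate
19 | (3S)-5-(9-borabicyclo[3.3.1]nonan-9-yl)-3-{[(tert-butyldimethylsilyl)oxy]methyl}-N-methoxy-N-methylpentanamide | C1CCC2CCCC1B2CC[C@H](CO[Si](C)(C)C(C)(C)C)CC(=O)N(C)OC | intermediate
20 | (3S,6Z,8R,9R)-8-[(tert-butyldimethylsilyl)oxy]-3-{[(tert-butyldimethylsilyl)oxy]methyl}-N-methoxy-9-(4-methoxyphenoxy)-N,7-dimethylundeca-6,10-dienamide | C=C[C@@H](Oc1ccc(OC)cc1)[C@H](O[Si](C)(C)C(C)(C)C)/C(C)=C\CC[C@H](CO[Si](C)(C)C(C)(C)C)CC(=O)N(C)OC | intermediate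
21 | (3S,6Z,8R,9R)-8-[(tert-butyldimethylsilyl)oxy]-3-{[(tert-butyldimethylsilyl)oxy]methyl}-9-hydroxy-N-methoxy-N,7-dimethylundeca-6,10-dienamide | C=C[C@@H](O)[C@H](O[Si](C)(C)C(C)(C)C)/C(C)=C\CC[C@H](CO[Si](C)(C)C(C)(C)C)CC(=O)N(C)OC | intermediate
22 | (3S,6Z,8R,9R)-8-[(tert-butyldimethylsilyl)oxy]-3-{[(tert-butyldimethylsilyl)oxy]methyl}-9-hydroxy-7-methylundeca-6,10-dienal | C=C[C@@H](O)[C@H](O[Si](C)(C)C(C)(C)C)/C(C)=C\CC[C@H](CO[Si](C)(C)C(C)(C)C)CC=O | intermediate
23 | 2-(bromomethyl)prop-2-enoic acid | C=C(CBr)C(=O)O | starting material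
24 | (3R,4R,5Z,9S)-4-[(tert-butyldimethylsilyl)oxy]-9-{[(tert-butyldimethylsilyl)oxy]methyl}-5-methyl-11-oxoundeca-1,5-dien-3-yl 2-(bromomethyl)prop-2-enoate | C=C[C@@H](OC(=O)C(=C)CBr)[C@H](O[Si](C)(C)C(C)(C)C)/C(C)=C\CC[C@H](CO[Si](C)(C)C(C)(C)C)CC=O | intermediate
25 | (3S,6Z,8R)-8-[(2R)-4-(bromomethyl)-5-oxo-2,5-dihydrofuran-2-yl]-8-[(tert-butyldimethylsilyl)oxy]-3-{[(tert-butyldimethylsilyl)oxy]methyl}-7-methyloct-6-enal | O=CC[C@@H](CO[Si](C)(C)C(C)(C)C)CC/C=C(/C)[C@@H](O[Si](C)(C)C(C)(C)C)[C@@H]1OC(=O)C(CBr)=C1 | intermediate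
26 | dichloro{[(5R)-5-{(1R,2Z,6S)-1-[(tert-butyldimethylsilyl)oxy]-6-{[(tert-butyldimethylsilyl)oxy]methyl}-2-methyl-8-oxooct-2-en-1-yl}-2-oxo-2,5-dihydrofuran-3-yl]methyl}chromium | O=CC[C@@H](CO[Si](C)(C)C(C)(C)C)CC/C=C(/C)[C@@H](O[Si](C)(C)C(C)(C)C)[C@@H]1OC(=O)C(C[Cr](Cl)Cl)=C1 | intermediate
27 | (3aS,4R,6S,9Z,11R,11aR)-11-[(tert-butyldimethylsilyl)oxy]-6-{[(tert-butyldimethylsilyl)oxy]methyl}-4-hydroxy-10-methyl-3-methylidene-3a,4,5,6,7,8,11,11a-octahydrocyclodeca[b]furan-2(3H)-one | C=C1C(=O)O[C@@H]2[C@@H]1[C@H](O)C[C@@H](CO[Si](C)(C)C(C)(C)C)CC/C=C(/C)[C@H]2O[Si](C)(C)C(C)(C)C | intermediate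
28 | (2R)-2-methylbutanoic acid | CC[C@@H](C)C(=O)O | starting material
29 | (3aS,4S,6S,9Z,11R,11aR)-11-[(tert-butyldimethylsilyl)oxy]-6-{[(tert-butyldimethylsilyl)oxy]methyl}-10-methyl-3-methylidene-2-oxo-2,3,3a,4,5,6,7,8,11,11a-decahydrocyclodeca[b]furan-4-yl (2R)-2-methylbutanoate | C=C1C(=O)O[C@@H]2[C@@H]1[C@@H](OC(=O)[C@H](C)CC)C[C@@H](CO[Si](C)(C)C(C)(C)C)CC/C=C(/C)[C@H]2O[Si](C)(C)C(C)(C)C | intermediate
30 | (3aS,4S,6S,9Z,11R,11aR)-11-hydroxy-6-(hydroxymethyl)-10-methyl-3-methylidene-2-oxo-2,3,3a,4,5,6,7,8,11,11a-decahydrocyclodeca[b]furan-4-yl (2R)-2-methylbutanoate | C=C1C(=O)O[C@@H]2[C@@H]1[C@@H](OC(=O)[C@H](C)CC)C[C@@H](CO)CC/C=C(/C)[C@H]2O | target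

**Step count and risk**

Total step count: 16. Longest linear sequence: 12 steps (steps 1–4 and 9–16, from prop-2-yn-1-ol); the eastern branch (steps 5–8) is 4 steps.

The three steps most likely to fail:

Step 14 (ring closure). The risks are oligomerisation, a cis-fused lactone, or a C4 outcome that differs from the chair prediction. The fallback makes the chromium allylation intermolecular and closes the ring at C8–C9 instead. It sets out from 9 and also uses 18, 23 and 28. Cleavage of the aryl ether of 9 with (NH4)2Ce(NO3)6 gives the allylic alcohol F1. Carbodiimide esterification with 23 gives the bromomethylacrylate F2, and ring-closing metathesis gives the iodovinyl bromomethylbutenolide F3. Reduction of 18 with i-Bu2AlH gives the pentenal F4. CrCl2 joins F3 and F4 through the same chair transition state to the open-chain anti adduct F5. Mitsunobu esterification with 28 inverts the carbinol and gives the open-chain ester F6. Hydroboration of the vinyl group of F6 with 9-BBN-H, then intramolecular B-alkyl Suzuki coupling onto the vinyl iodide (Pd(dppf)Cl2, AsPh3, Cs2CO3, high dilution), closes the ten-membered ring and comes back to the route at 29.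

Step 15 (Mitsunobu inversion). The risk is that SN2 at a ten-membered-ring carbinol is slow and elimination toward C3a competes. The fallback sets C4 by hydride addition instead of substitution and sets out from 27. Dess–Martin oxidation with NaHCO3 buffer gives the C4 ketone F7. Corey–Bakshi–Shibata reduction with the (R)-oxazaborolidine and catecholborane at −78 °C gives the (4S)-alcohol F8 under reagent control. Carbodiimide/DMAP esterification with 28, now with retention, comes back to the route at 29.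

Step 13 (metathesis). The risk is that the electron-poor 1,1-disubstituted olefin carrying an allylic bromide closes slowly or degrades the catalyst. The fallback replaces the bromide by an acetate and generates the nucleophile by umpolung, and it sets out from 22. Carbodiimide esterification with 2-[(acetyloxy)methyl]prop-2-enoic acid gives the acetoxymethylacrylate F9, and ring-closing metathesis gives the acetoxymethylbutenolide F10. Zerovalent palladium (Pd(PPh3)4) ionises the allylic acetate, and Et2Zn transmetallates the π-allylpalladium to an allylzinc that adds to the tethered aldehyde through the same chair. This comes back to the route at 27.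

Further compounds
F1 | step 14 | (3R,4R,5Z)-4-[(tert-butyldimethylsilyl)oxy]-6-iodo-5-methylhexa-1,5-dien-3-ol | C=C[C@@H](O)[C@H](O[Si](C)(C)C(C)(C)C)/C(C)=C\I
F2 | step 14 | (3R,4R,5Z)-4-[(tert-butyldimethylsilyl)oxy]-6-iodo-5-methylhexa-1,5-dien-3-yl 2-(bromomethyl)prop-2-enoate | C=C[C@@H](OC(=O)C(=C)CBr)[C@H](O[Si](C)(C)C(C)(C)C)/C(C)=C\I
F3 | step 14 | (5R)-3-(bromomethyl)-5-{(1R,2Z)-1-[(tert-butyldimethylsilyl)oxy]-3-iodo-2-methylprop-2-en-1-yl}furan-2(5H)-one | I/C=C(/C)[C@@H](O[Si](C)(C)C(C)(C)C)[C@@H]1OC(=O)C(CBr)=C1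
F4 | step 14 | (3R)-3-{[(tert-butyldimethylsilyl)oxy]methyl}pent-4-enal | C=C[C@H](CO[Si](C)(C)C(C)(C)C)CC=O
F5 | step 14 | (4S,5R)-5-{(1R,2Z)-1-[(tert-butyldimethylsilyl)oxy]-3-iodo-2-methylprop-2-en-1-yl}-4-[(1R,3R)-3-{[(tert-butyldimethylsilyl)oxy]methyl}-1-hydroxypent-4-en-1-yl]-3-methylideneoxolan-2-one | C=C1C(=O)O[C@@H]([C@H](O[Si](C)(C)C(C)(C)C)/C(C)=C\I)[C@@H]1[C@H](O)C[C@@H](CO[Si](C)(C)C(C)(C)C)C=C
F6 | step 14 | (1S,3R)-1-[(2R,3S)-2-{(1R,2Z)-1-[(tert-butyldimethylsilyl)oxy]-3-iodo-2-methylprop-2-en-1-yl}-4-methylidene-5-oxooxolan-3-yl]-3-{[(tert-butyldimethylsilyl)oxy]methyl}pent-4-en-1-yl (2R)-2-methylbutanoate | C=C1C(=O)O[C@@H]([C@H](O[Si](C)(C)C(C)(C)C)/C(C)=C\I)[C@@H]1[C@@H](OC(=O)[C@H](C)CC)C[C@@H](CO[Si](C)(C)C(C)(C)C)C=C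
F7 | step 15 | (3aR,6S,9Z,11R,11aR)-11-[(tert-butyldimethylsilyl)oxy]-6-{[(tert-butyldimethylsilyl)oxy]methyl}-10-methyl-3-methylidene-3a,5,6,7,8,11a-hexahydrocyclodeca[b]furan-2,4(3H,11H)-dione | C=C1C(=O)O[C@@H]2[C@@H]1C(=O)C[C@@H](CO[Si](C)(C)C(C)(C)C)CC/C=C(/C)[C@H]2O[Si](C)(C)C(C)(C)C
F8 | step 15 | (3aS,4S,6S,9Z,11R,11aR)-11-[(tert-butyldimethylsilyl)oxy]-6-{[(tert-butyldimethylsilyl)oxy]methyl}-4-hydroxy-10-methyl-3-methylidene-3a,4,5,6,7,8,11,11a-octahydrocyclodeca[b]furan-2(3H)-one | C=C1C(=O)O[C@@H]2[C@@H]1[C@@H](O)C[C@@H](CO[Si](C)(C)C(C)(C)C)CC/C=C(/C)[C@H]2O[Si](C)(C)C(C)(C)C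
F9 | step 13 | (3R,4R,5Z,9S)-4-[(tert-butyldimethylsilyl)oxy]-9-{[(tert-butyldimethylsilyl)oxy]methyl}-5-methyl-11-oxoundeca-1,5-dien-3-yl 2-[(acetyloxy)methyl]prop-2-enoate | C=C[C@@H](OC(=O)C(=C)COC(C)=O)[C@H](O[Si](C)(C)C(C)(C)C)/C(C)=C\CC[C@H](CO[Si](C)(C)C(C)(C)C)CC=O
F10 | step 13 | [(5R)-5-{(1R,2Z,6S)-1-[(tert-butyldimethylsilyl)oxy]-6-{[(tert-butyldimethylsilyl)oxy]methyl}-2-methyl-8-oxooct-2-en-1-yl}-2-oxo-2,5-dihydrofuran-3-yl]methyl acetate | O=CC[C@@H](CO[Si](C)(C)C(C)(C)C)CC/C=C(/C)[C@@H](O[Si](C)(C)C(C)(C)C)[C@@H]1OC(=O)C(COC(C)=O)=C1
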